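**Retrosynthetic overview**
- The target comes from 2-oxolabda-7,13E-diene-15,19-diyl diacetate by an equatorial-selective ketone reduction, then steric differentiation of the two acetates.
- Ring A and then ring B (bonds C4–C5, then C9–C10) form in one proton-in/proton-out cation–olefin cascade. The substrate is an acyclic C20 (Z)-γ-acetoxy enone that already carries the C2 and C19 oxygens, and the cascade ends by loss of H-7.
- The C20 chain comes from a three-component carbonylative Stille union: C15 allylic chloride + CO + C4 (Z)-vinylstannane.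
- The chloride comes from (2E,6E)-farnesyl acetate, and the stannane from propargyl alcohol.

Assumption: the SMILES is read as the normal labdane series (10β-CH3, 5α-H, 9α-H, axial 4β-CH2OAc, equatorial 2α-OH), and the (S,S)-acid of step 5 is assumed to give this series; if the first run shows the opposite sense, the (R,R)-acid is used.

The chiral acid of step 5, "IDPi acid", is the imidodiphosphorimidate HN[P(=NSO2CF3)(O2Ar*)]2. O2Ar* is (S)-3,3'-bis[3,5-bis(trifluoromethyl)phenyl]-1,1'-binaphthalene-2,2'-diolate. The formula is C74H33F30N3O8P2S2.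

**Step 1**
Reactants: 1 (2E,6E)-farnesyl acetate
Product: 2 (2E,6E,10E)-12-hydroxy-3,7,11-trimethyldodeca-2,6,10-trien-1-yl acetate
Conditions: SeO2 (10 mol %), salicylic acid (10 mol %), t-BuOOH (3.5 equiv), CH2Cl2, 0 °C to rt
Reagents that add atoms: tert-butyl hydroperoxide CC(C)(C)OO (oxygen relayed through catalytic SeO2, O=[Se]=O)
Why: Riley allylic oxidation (ene reaction, then [2,3]-sigmatropic shift) attacks the E-methyl group of the exposed terminal trisubstituted alkene, which fixes the E geometry of the future C5=C10 alkene and leaves the acetate untouched.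

**Step 2**
Reactants: 2 (2E,6E,10E)-12-hydroxy-3,7,11-trimethyldodeca-2,6,10-trien-1-yl acetate
Product: 3 (2E,6E,10E)-12-chloro-3,7,11-trimethyldodeca-2,6,10-trien-1-yl acetate
Conditions: PPh3 (1.3 equiv), CCl4 (5 equiv), CH2Cl2, rt
Reagents that add atoms: carbon tetrachloride ClC(Cl)(Cl)Cl
Why: In this Appel reaction chloride displaces the primary allylic oxyphosphonium by SN2 without allylic shift or E/Z loss, and esters are inert.

**Step 3**
Reactants: 4 propargyl alcohol
Product: 7 (Z)-2-methyl-3-(tributylstannyl)prop-2-en-1-yl acetate, via vinylmagnesium alkoxide 5 (not isolated), via stannyl alkoxide 6 (not isolated)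
Conditions: MeMgBr (2.2 equiv), CuI (10 mol %), THF/Et2O, −10 °C to rt; Bu3SnCl (1.1 equiv), 0 °C; Ac2O (2 equiv), 0 °C to rt
Reagents that add atoms: methylmagnesium bromide C[Mg]Br; tributyltin chloride CCCC[Sn](Cl)(CCCC)CCCC; acetic anhydride CC(=O)OC(C)=O
Why: Alkoxide-directed, copper-catalysed anti-carbomagnesiation puts CH3 on the inner alkyne carbon and holds Mg cis to CH2O in a five-membered chelate, so stannylation with retention and O-acetylation of the magnesium alkoxide give only the Z isomer.

**Step 4**
Reactants: 3 (2E,6E,10E)-12-chloro-3,7,11-trimethyldodeca-2,6,10-trien-1-yl acetate; 7 (Z)-2-methyl-3-(tributylstannyl)prop-2-en-1-yl acetate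
Product: 8 (2Z,6E,10E,14E)-2,6,10,14-tetramethyl-4-oxohexadeca-2,6,10,14-tetraene-1,16-diyl diacetate
Conditions: Pd2(dba)3 (2.5 mol %), P(2-furyl)3 (10 mol %), CO (3 atm), THF, 45 °C, dark; buffered silica
Reagents that add atoms: carbon monoxide [C-]#[O+]
Why: In this carbonylative Stille coupling the allyl chloride adds to zerovalent palladium, CO inserts at the primary allyl terminus and the vinyl group transfers with retention, so both E and Z geometries are kept; the two allylic acetates ionise far more slowly than the chloride with this weakly donating ligand.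

**Step 5**
Reactants: 8 (2Z,6E,10E,14E)-2,6,10,14-tetramethyl-4-oxohexadeca-2,6,10,14-tetraene-1,16-diyl diacetate
Product: 11 2-oxolabda-7,13E-diene-15,19-diyl diacetate, via C8 labdenyl cation 9 (not isolated), via bicyclic enol 10 (not isolated)
Conditions: (S,S)-IDPi acid C74H33F30N3O8P2S2 (5 mol %), 4 Å MS, CHCl3, −55 °C, 48 h; Et3N quench
Reagents that add atoms: none
Why: Proposed new method: the β,β-disubstituted enone is the most basic site, so the confined acid protonates only its oxygen (isolated alkenes are not protonated at this temperature) and gives a hydroxyallyl cation with tertiary carbenium character at C4; in its s-trans form C5=C10 captures this cation 6-endo and C9=C8 then closes ring B through a chair–chair array, so the Z-CH2OAc becomes the axial 4β group, the two E alkenes give 5α-H/10β-CH3 and 9α-H, and the chiral phosphorimidate ion pair chooses the face of C4 and thus the absolute series; C13=C14 is deactivated by its allylic acetate, the same anion removes the axial H-7 to give the trisubstituted 7-ene, and the enol tautomerises; the closest known reaction types are the confined-acid asymmetric Nazarov cyclization of simple divinyl ketones, the confined-acid polyene cyclization of homofarnesol, the Lewis acid induced conjugate addition of alkenes to enones, and the acid cycloalkylation of benzyl vinyl ketones to 4,4-disubstituted 2-tetralones.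

**Step 6**
Reactants: 11 2-oxolabda-7,13E-diene-15,19-diyl diacetate
Product: 12 2α-hydroxylabda-7,13E-diene-15,19-diyl diacetate
Conditions: SmI2 (2.5 equiv, 0.1 M in THF), H2O (25 equiv), 0 °C, 15 min
Reagents that add atoms: none
Why: Single-electron ketone reduction through a ketyl and a carbinyl-samarium species places oxygen equatorial, away from the syn-axial C19 and C20 groups, and the small proton enters axially, as in dissolving-metal reduction of 11-oxo steroids to the equatorial alcohol; hydride reagents would attack the open α face and give 2β-OH; acetates, including the allylic one, are inert without zerovalent palladium.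

**Step 7**
Reactants: 12 2α-hydroxylabda-7,13E-diene-15,19-diyl diacetate
Product: 13 19-acetoxylabda-7,13E-diene-2α,15-diol
Conditions: K2CO3 (0.2 equiv), MeOH, 0 °C, stopped at full conversion of 12
Reagents that add atoms: none
Why: Base-catalysed transesterification removes the unhindered primary allylic C15 acetate much faster than the neopentyl axial C19 acetate; the equatorial 2α-OH is too far from C19 for acyl migration, and no stereocentre is touched.

**Compound list**
1 | (2E,6E)-farnesyl acetate | CC(C)=CCC/C(C)=C/CC/C(C)=C/COC(C)=O | starting material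
2 | (2E,6E,10E)-12-hydroxy-3,7,11-trimethyldodeca-2,6,10-trien-1-yl acetate | OC/C(C)=C/CC/C(C)=C/CC/C(C)=C/COC(C)=O | intermediate
3 | (2E,6E,10E)-12-chloro-3,7,11-trimethyldodeca-2,6,10-trien-1-yl acetate | ClC/C(C)=C/CC/C(C)=C/CC/C(C)=C/COC(C)=O | intermediate
4 | propargyl alcohol | C#CCO | starting material
5 | (Z)-3-(bromomagnesio)-2-methylprop-2-en-1-olate bromomagnesium salt (Mg cis to CH2O) | Br[Mg]/C=C(/C)CO[Mg]Br | intermediate
6 | bromomagnesium (Z)-2-methyl-3-(tributylstannyl)prop-2-en-1-olate | CCCC[Sn](CCCC)(CCCC)/C=C(/C)CO[Mg]Br | intermediate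
7 | (Z)-2-methyl-3-(tributylstannyl)prop-2-en-1-yl acetate (Sn cis to CH2OAc) | CCCC[Sn](CCCC)(CCCC)/C=C(/C)COC(C)=O | intermediate
8 | (2Z,6E,10E,14E)-2,6,10,14-tetramethyl-4-oxohexadeca-2,6,10,14-tetraene-1,16-diyl diacetate (CH2OAc cis to the ketone carbon) | CC(=O)OC/C(C)=C\C(=O)C/C(C)=C/CC/C(C)=C/CC/C(C)=C/COC(C)=O | intermediate
9 | 15,19-diacetoxy-2-hydroxylabda-2,13E-dien-8-yl cation (4β-CH2OAc, 5α-H, 9α-H, 10β-CH3) | CC(=O)OC[C@@]1(C)C=C(O)C[C@]2(C)[C@@H](CC/C(C)=C/COC(C)=O)[C+](C)CC[C@@H]12 | intermediate
10 | 2-hydroxylabda-2,7,13E-triene-15,19-diyl diacetate (enol) | CC(=O)OC[C@@]1(C)C=C(O)C[C@]2(C)[C@@H](CC/C(C)=C/COC(C)=O)C(C)=CC[C@@H]12 | intermediate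
11 | 2-oxolabda-7,13E-diene-15,19-diyl diacetate (4β-axial CH2OAc, 4α-CH3, 5α-H, 9α-H, 10β-CH3) | CC(=O)OC[C@@]1(C)CC(=O)C[C@]2(C)[C@@H](CC/C(C)=C/COC(C)=O)C(C)=CC[C@@H]12 | intermediate
12 | 2α-hydroxylabda-7,13E-diene-15,19-diyl diacetate (equatorial OH) | CC(=O)OC[C@@]1(C)C[C@H](O)C[C@]2(C)[C@@H](CC/C(C)=C/COC(C)=O)C(C)=CC[C@@H]12 | intermediate
13 | 19-acetoxylabda-7,13E-diene-2α,15-diol (CNP0319060.1) | CC(=O)OC[C@@]1(C)C[C@H](O)C[C@]2(C)[C@@H](CC/C(C)=C/CO)C(C)=CC[C@@H]12 | target

**Total step count:** 7. **Longest linear sequence:** 6 (steps 1, 2, 4, 5, 6, 7).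

**Three steps most likely to fail**

Step 5 (bicyclisation).
- The risks are low enantioselectivity and E/Z scrambling at C3=C4 through reversible participation of the C19 acetate.
- Loss of AcOH could give the 2-alkyl-4-methylfuran, and shift of C5=C10 into conjugation could be followed by Nazarov closure.
- The 8(17)- and 8(9)-ene isomers could form, and C13=C14 could close a third ring.
- The fallback sets out from 8 and replaces catalyst control by a stoichiometric achiral Lewis acid followed by resolution.
- MeAlCl2 (3.5 equiv, CH2Cl2, −78 °C) ties up both acetates as aluminium complexes. It activates the enone as a cationic aluminium complex for the same cascade, and the Al–CH3 bond takes up the released proton as methane.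
- The product is the racemate, that is 11 together with its mirror image ent-2-oxolabda-7,13E-diene-15,19-diyl diacetate F4. F4 is removed by preparative supercritical-fluid chromatography on an amylose tris(3,5-dimethylphenylcarbamate) phase.
- The route is rejoined at 11.

Step 4 (carbonylative Stille).
- The risks are direct coupling without CO, ionisation of an allylic acetate, and migration of the β,γ-alkene into conjugation.
- The fallback sets out from 3 and 7 and builds the ketone stepwise.
- Palladium-catalysed formylation of 3 (Pd(PPh3)4, CO 3 atm, slow addition of Bu3SnH, THF, 50 °C) gives (2E,6E,10E)-3,7,11-trimethyl-13-oxotrideca-2,6,10-trien-1-yl acetate F1.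
- Iododestannylation of 7 (I2, CH2Cl2, 0 °C, retention) gives (Z)-3-iodo-2-methylprop-2-en-1-yl acetate F2.
- Nozaki–Hiyama–Kishi coupling of the two (CrCl2, 1 mol % NiCl2, DMF) gives (2Z,6E,10E,14E)-4-hydroxy-2,6,10,14-tetramethylhexadeca-2,6,10,14-tetraene-1,16-diyl diacetate F3 as the racemic carbinol.
- Oxidation with Dess–Martin periodinane and NaHCO3 removes that centre and rejoins the route at 8.

Step 6 (equatorial-selective reduction).
- The risk is a poor 2α:2β ratio.
- The fallback sets out from 11 and uses the intrinsic hydride bias followed by inversion.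
- NaBH4 (MeOH, −20 °C) attacks the open α face and gives 2β-hydroxylabda-7,13E-diene-15,19-diyl diacetate F5.
- Mitsunobu inversion with chloroacetic acid (PPh3, DIAD, toluene) gives 2α-(chloroacetoxy)labda-7,13E-diene-15,19-diyl diacetate F6.
- K2CO3 in MeOH at 0 °C then removes the chloroacetate and the C15 acetate together, and the route is rejoined at 13.

**Further compounds**
F1 | step 4 | (2E,6E,10E)-3,7,11-trimethyl-13-oxotrideca-2,6,10-trien-1-yl acetate | O=CC/C(C)=C/CC/C(C)=C/CC/C(C)=C/COC(C)=O
F2 | step 4 | (Z)-3-iodo-2-methylprop-2-en-1-yl acetate | I/C=C(/C)COC(C)=O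
F3 | step 4 | (2Z,6E,10E,14E)-4-hydroxy-2,6,10,14-tetramethylhexadeca-2,6,10,14-tetraene-1,16-diyl diacetate (racemic carbinol) | CC(=O)OC/C(C)=C\C(O)C/C(C)=C/CC/C(C)=C/CC/C(C)=C/COC(C)=O
F4 | step 5 | ent-2-oxolabda-7,13E-diene-15,19-diyl diacetate | CC(=O)OC[C@]1(C)CC(=O)C[C@@]2(C)[C@H](CC/C(C)=C/COC(C)=O)C(C)=CC[C@H]12
F5 | step 6 | 2β-hydroxylabda-7,13E-diene-15,19-diyl diacetate | CC(=O)OC[C@@]1(C)C[C@@H](O)C[C@]2(C)[C@@H](CC/C(C)=C/COC(C)=O)C(C)=CC[C@@H]12
F6 | step 6 | 2α-(chloroacetoxy)labda-7,13E-diene-15,19-diyl diacetate | CC(=O)OC[C@@]1(C)C[C@H](OC(=O)CCl)C[C@]2(C)[C@@H](CC/C(C)=C/COC(C)=O)C(C)=CC[C@@H]12
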